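**Plan**
- Locants (tetralin): C1 aryl methine, C2 carbinol carbon carrying carboxyl C10, C3 carbinol carbon carrying hydroxymethyl C9, C4 benzylic CH2, C4a/C8a the fusion carbons of ring A; O2 and O3 are the carbinol oxygens.
- Retrosynthetic cuts, in order: the four O–benzyl bonds; C9–O and the C10–O3 bond of an iodomethyl β-lactone; C3–O3 and C9–I (back to the exocyclic C3=C9 alkene of a 3-methylene acid); C2–C3; C2–O2; C1–aryl; C4a–C4.
- Forward: ring A aldehyde with a 2-bromoallyl arm → (E)-enoate → 3,3-diarylpropanoate → α-benzyloxy ester → carbocycle (C2–C3) → acid → oxetanone fused at C2–C3 → diol → debenzylation.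
- Enabling feature: on the six-membered carbocycle, C10 (on C2) is cis to O3 and O2 is trans to O3. The C2 carboxylate can therefore reach C3 of the exocyclic C3=C9 alkene from the correct face, through a four-membered lactone that can only be cis-fused.
- Stereochemistry: C1 from a Rh/chiral-diene conjugate arylation; C2 from C1 in the ring closure; C3 from C2 through the fused β-lactone.

Key step: step 13

Assumption: with (R,R)-Ph-bod* the aryl group is taken to add to the Re face of C-β of enoate 9 (the spatial sense that turns cyclohexenone into (R)-3-phenylcyclohexanone); if the sense is found reversed, the (S,S)-ligand is used and nothing else changes.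

**Step 1**
Reactants: 1 2-bromo-5-hydroxy-4-methoxybenzaldehyde (6-bromoisovanillin)
Product: 2 5-(benzyloxy)-2-bromo-4-methoxybenzaldehyde
Conditions: BnBr, K2CO3, DMF, rt
Reagents that add atoms: benzyl bromide, BrCc1ccccc1
Why: Williamson O-benzylation of the phenol; the bromine already sits para to this oxygen, the position that will carry C4.

**Step 2**
Reactants: 2 5-(benzyloxy)-2-bromo-4-methoxybenzaldehyde
Product: 3 2-[5-(benzyloxy)-2-bromo-4-methoxyphenyl]-1,3-dioxolane
Conditions: HOCH2CH2OH, p-TsOH (cat.), toluene, reflux, Dean–Stark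
Reagents that add atoms: ethylene glycol, OCCO
Why: Acid-catalysed acetalisation with azeotropic removal of water masks the aldehyde for the organomagnesium step.

**Step 3**
Reactants: 3 2-[5-(benzyloxy)-2-bromo-4-methoxyphenyl]-1,3-dioxolane; 4 2,3-dibromopropene
Product: 7 5-(benzyloxy)-2-(2-bromoprop-2-en-1-yl)-4-methoxybenzaldehyde, via aryl Grignard reagent 5 (not isolated), via bromoallyl dioxolane 6 (not isolated)
Conditions: Mg, LiCl, THF, 25–40 °C; CuI (5 mol %), 4 (1.5 equiv), −20 → 0 °C; then 2 M HCl, THF, rt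
Reagents that add atoms: water, O
Why: Magnesium insertion gives the aryl Grignard reagent, copper-catalysed allylic substitution at the allylic C–Br of 4 (the vinylic bromide is inert) forms C4a–C4, and aqueous acid then hydrolyses the dioxolane.

**Step 4**
Reactants: 7 5-(benzyloxy)-2-(2-bromoprop-2-en-1-yl)-4-methoxybenzaldehyde; 8 tert-butyl (triphenyl-λ5-phosphanylidene)acetate
Product: 9 tert-butyl (2E)-3-[5-(benzyloxy)-2-(2-bromoprop-2-en-1-yl)-4-methoxyphenyl]prop-2-enoate
Conditions: toluene, 80 °C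
Reagents that add atoms: none
Why: Wittig olefination with a stabilised ylide should give the (E)-enoate and brings in C2 and C10.

**Step 5**
Reactants: 10 5-bromo-2-hydroxy-3-methoxybenzaldehyde
Product: 12 5-bromo-3-methoxybenzene-1,2-diol, via aryl formate 11 (not isolated)
Conditions: 30 % H2O2, aq. NaOH, 0 °C → rt, N2; then HCl
Reagents that add atoms: hydrogen peroxide, OO
Why: Dakin oxidation (aryl migration in the peroxide adduct of the ortho-hydroxybenzaldehyde, then formate hydrolysis) puts the second oxygen where the formyl group was, so bromine ends meta to both outer oxygens, a pattern that bromination of a 3-methoxycatechol diether would not give.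

**Step 6**
Reactants: 12 5-bromo-3-methoxybenzene-1,2-diol
Product: 13 1,2-bis(benzyloxy)-5-bromo-3-methoxybenzene
Conditions: BnBr (2.3 equiv), K2CO3, DMF, 60 °C
Reagents that add atoms: benzyl bromide, BrCc1ccccc1
Why: Double Williamson benzylation protects the catechol in a form that the final hydrogenolysis removes.

**Step 7**
Reactants: 13 1,2-bis(benzyloxy)-5-bromo-3-methoxybenzene
Product: 16 [3,4-bis(benzyloxy)-5-methoxyphenyl]boronic acid, via aryllithium 14 (not isolated), via lithium aryltriisopropoxyborate 15 (not isolated)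
Conditions: n-BuLi, THF, −78 °C; B(OiPr)3, −78 °C → rt; 1 M HCl
Reagents that add atoms: triisopropyl borate, CC(C)OB(OC(C)C)OC(C)C; water, O
Why: Bromine–lithium exchange, trapping of the aryllithium by the borate ester and acidic hydrolysis is the standard route to an arylboronic acid.

**Step 8**
Reactants: 9 tert-butyl (2E)-3-[5-(benzyloxy)-2-(2-bromoprop-2-en-1-yl)-4-methoxyphenyl]prop-2-enoate; 16 [3,4-bis(benzyloxy)-5-methoxyphenyl]boronic acid
Product: 17 tert-butyl (3S)-3-[5-(benzyloxy)-2-(2-bromoprop-2-en-1-yl)-4-methoxyphenyl]-3-[3,4-bis(benzyloxy)-5-methoxyphenyl]propanoate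
Conditions: [RhCl(C2H4)2]2 (2.5 mol %), (R,R)-Ph-bod* (5.5 mol %), KOH (20 mol %), 16 (2.5 equiv), dioxane/H2O 10:1, 50 °C
Reagents that add atoms: none
Why: Hayashi–Miyaura conjugate arylation: the arylrhodium(I) species adds to the Re face of C-β selected by the C2-symmetric diene and so sets C1 as (S), water protonates the rhodium enolate faster than it can engage the bromoalkene, and the vinylic bromide is not expected to react with rhodium(I) at this temperature.

**Step 9**
Reactants: 17 tert-butyl (3S)-3-[5-(benzyloxy)-2-(2-bromoprop-2-en-1-yl)-4-methoxyphenyl]-3-[3,4-bis(benzyloxy)-5-methoxyphenyl]propanoate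
Product: 18 tert-butyl (3S)-3-[5-(benzyloxy)-2-(2-bromoprop-2-en-1-yl)-4-methoxyphenyl]-3-[3,4-bis(benzyloxy)-5-methoxyphenyl]-2-hydroxypropanoate (C2 epimers)
Conditions: KHMDS, THF, −78 °C; (±)-trans-2-(phenylsulfonyl)-3-phenyloxaziridine; AcOH
Reagents that add atoms: 2-(phenylsulfonyl)-3-phenyloxaziridine, O=S(=O)(c1ccccc1)N1OC1c1ccccc1
Why: Davis hydroxylation of the potassium ester enolate installs O2; the C2 configuration formed here is of no consequence because C2 is planarised again in step 11, and the benzhydryl C1–H is not acidic enough to be touched.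

**Step 10**
Reactants: 18 tert-butyl (3S)-3-[5-(benzyloxy)-2-(2-bromoprop-2-en-1-yl)-4-methoxyphenyl]-3-[3,4-bis(benzyloxy)-5-methoxyphenyl]-2-hydroxypropanoate (C2 epimers)
Product: 19 tert-butyl (3S)-2-(benzyloxy)-3-[5-(benzyloxy)-2-(2-bromoprop-2-en-1-yl)-4-methoxyphenyl]-3-[3,4-bis(benzyloxy)-5-methoxyphenyl]propanoate (C2 epimers)
Conditions: NaH, BnBr, Bu4NI (cat.), THF/DMF, 0 °C → rt
Reagents that add atoms: benzyl bromide, BrCc1ccccc1
Why: Williamson benzylation of the secondary alkoxide caps O2, so that it neither forms a dianion in step 11 nor competes for the iodonium ion in step 13.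

**Step 11**
Reactants: 19 tert-butyl (3S)-2-(benzyloxy)-3-[5-(benzyloxy)-2-(2-bromoprop-2-en-1-yl)-4-methoxyphenyl]-3-[3,4-bis(benzyloxy)-5-methoxyphenyl]propanoate (C2 epimers)
Product: 20 tert-butyl (1S,2S)-2,7-bis(benzyloxy)-1-[3,4-bis(benzyloxy)-5-methoxyphenyl]-6-methoxy-3-methylidene-1,2,3,4-tetrahydronaphthalene-2-carboxylate
Conditions: Pd2(dba)3 (5 mol %), P(t-Bu)3 (12 mol %), LiHMDS (1.5 equiv), toluene, rt → 60 °C
Reagents that add atoms: none
Why: Palladium-catalysed intramolecular α-alkenylation of the ester enolate (Buchwald–Hartwig-type enolate coupling) closes C2–C3 to the six-membered ring; C2 is set by C1, because in the product-like transition state the bulky tert-butoxycarbonyl group should take the position anti to the pseudoaxial C1 aryl group (no eclipsing with the new exocyclic methylene) and leave the smaller benzyloxy group cis to the aryl group.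

**Step 12**
Reactants: 20 tert-butyl (1S,2S)-2,7-bis(benzyloxy)-1-[3,4-bis(benzyloxy)-5-methoxyphenyl]-6-methoxy-3-methylidene-1,2,3,4-tetrahydronaphthalene-2-carboxylate
Product: 22 (1S,2S)-2,7-bis(benzyloxy)-1-[3,4-bis(benzyloxy)-5-methoxyphenyl]-6-methoxy-3-methylidene-1,2,3,4-tetrahydronaphthalene-2-carboxylic acid, via trimethylsilyl ester 21 (not isolated)
Conditions: TMSOTf, 2,6-lutidine, CH2Cl2, 0 °C → rt; aqueous work-up at pH 4
Reagents that add atoms: none
Why: Silyl triflate-mediated tert-butyl ester cleavage proceeds by alkyl–oxygen fission with loss of isobutene, so crowding at C10 does not matter, and the lutidine buffer keeps protic acid away from the exocyclic alkene and the benzyl ethers.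

**Step 13**
Reactants: 22 (1S,2S)-2,7-bis(benzyloxy)-1-[3,4-bis(benzyloxy)-5-methoxyphenyl]-6-methoxy-3-methylidene-1,2,3,4-tetrahydronaphthalene-2-carboxylic acid
Product: 23 (1S,2S,3S)-2,7-bis(benzyloxy)-1-[3,4-bis(benzyloxy)-5-methoxyphenyl]-3-hydroxy-3-(iodomethyl)-6-methoxy-1,2,3,4-tetrahydronaphthalene-2-carboxylic acid β-lactone (oxetan-2-one cis-fused at C2–C3, ester bond C10–O3)
Conditions: I2 (3 equiv), NaHCO3 (4 equiv), MeCN, 0 °C, dark; cold aq. Na2S2O3 wash; crude product used at once
Reagents that add atoms: iodine, II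
Why: Iodine activates the exocyclic C3=C9 alkene as an iodonium ion whose positive charge lies mainly on the tertiary carbon C3, and the C10 carboxylate, held axial on the neighbouring quaternary C2, attacks C3 anti to iodine while iodine stays on C9; the closest known reaction type is the kinetic halolactonisation of β,γ-unsaturated acids to β-lactones under bicarbonate conditions. The oxetanone closes in the 4-exo-trig mode, whereas the 5-endo alternative would require attack at the primary carbon C9 and leave a tertiary iodide, which is disfavoured electronically and geometrically. The new stereocentre C3 is controlled by C2, because a four-membered lactone fused to the six-membered ring can only be cis-fused, so O3 must enter on the face that carries C10, the face opposite to O2. The step needs 4-exo over 5-endo closure, which the 1,1-disubstituted alkene and the fully substituted C2 secure, and alkene over arene iodination, which buffered molecular iodine at 0 °C in the dark should secure since it does not iodinate alkoxybenzenes at a useful rate. The benzyl group on O2 keeps that oxygen from competing for the iodonium ion.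

**Step 14**
Reactants: 23 the iodomethyl β-lactone of step 13
Product: 26 (1S,2S,3R)-2,7-bis(benzyloxy)-1-[3,4-bis(benzyloxy)-5-methoxyphenyl]-3-hydroxy-3-(hydroxymethyl)-6-methoxy-1,2,3,4-tetrahydronaphthalene-2-carboxylic acid (tetra-O-benzylplicatic acid), via iodohydrin acid 24 (not isolated), via spiro-epoxy acid 25 (not isolated)
Conditions: 2 M NaOH, 1,4-dioxane, 0 °C → rt, then 90 °C; HCl to pH 2
Reagents that add atoms: sodium hydroxide, [Na+].[OH-]
Why: Hydroxide opens the strained β-lactone at the acyl carbon, the freed C3 alkoxide displaces the neighbouring iodide (3-exo-tet Williamson closure) to the spiro-epoxide, and hot hydroxide opens this 2,2-disubstituted oxirane at the primary carbon C9 by SN2, so the C3–O3 bond is never broken and C3 keeps its configuration, while the carboxylate form of the intermediates disfavours retro-aldol cleavage of C2–C3.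

**Step 15**
Reactants: 26 tetra-O-benzylplicatic acid
Product: 27 plicatic acid, (1S,2S,3R)-1-(3,4-dihydroxy-5-methoxyphenyl)-2,3,7-trihydroxy-3-(hydroxymethyl)-6-methoxy-1,2,3,4-tetrahydronaphthalene-2-carboxylic acid
Conditions: H2 (1–4 bar), Pd(OH)2/C, THF/MeOH (degassed), rt
Reagents that add atoms: none
Why: Catalytic hydrogenolysis cleaves the three aryl benzyl ethers and the tertiary alkyl benzyl ether at their O–CH2Ph bonds without touching any stereocentre.

**Compound list**
1 | 2-bromo-5-hydroxy-4-methoxybenzaldehyde | COc1cc(Br)c(C=O)cc1O | starting material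
2 | 5-(benzyloxy)-2-bromo-4-methoxybenzaldehyde | COc1cc(Br)c(C=O)cc1OCc1ccccc1 | intermediate
3 | 2-[5-(benzyloxy)-2-bromo-4-methoxyphenyl]-1,3-dioxolane | COc1cc(Br)c(C2OCCO2)cc1OCc1ccccc1 | intermediate
4 | 2,3-dibromopropene | C=C(Br)CBr | starting material
5 | [4-(benzyloxy)-2-(1,3-dioxolan-2-yl)-5-methoxyphenyl]magnesium bromide | COc1cc([Mg]Br)c(C2OCCO2)cc1OCc1ccccc1 | intermediate
6 | 2-[5-(benzyloxy)-2-(2-bromoprop-2-en-1-yl)-4-methoxyphenyl]-1,3-dioxolane | COc1cc(CC(Br)=C)c(C2OCCO2)cc1OCc1ccccc1 | intermediate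
7 | 5-(benzyloxy)-2-(2-bromoprop-2-en-1-yl)-4-methoxybenzaldehyde | COc1cc(CC(Br)=C)c(C=O)cc1OCc1ccccc1 | intermediate
8 | tert-butyl (triphenyl-λ5-phosphanylidene)acetate | CC(C)(C)OC(=O)C=P(c1ccccc1)(c1ccccc1)c1ccccc1 | starting material
9 | tert-butyl (2E)-3-[5-(benzyloxy)-2-(2-bromoprop-2-en-1-yl)-4-methoxyphenyl]prop-2-enoate | COc1cc(CC(Br)=C)c(/C=C/C(=O)OC(C)(C)C)cc1OCc1ccccc1 | intermediate
10 | 5-bromo-2-hydroxy-3-methoxybenzaldehyde | COc1cc(Br)cc(C=O)c1O | starting material
11 | 5-bromo-2-hydroxy-3-methoxyphenyl formate | COc1cc(Br)cc(OC=O)c1O | intermediate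
12 | 5-bromo-3-methoxybenzene-1,2-diol | COc1cc(Br)cc(O)c1O | intermediate
13 | 1,2-bis(benzyloxy)-5-bromo-3-methoxybenzene | COc1cc(Br)cc(OCc2ccccc2)c1OCc1ccccc1 | intermediate
14 | [3,4-bis(benzyloxy)-5-methoxyphenyl]lithium | [Li]c1cc(OC)c(OCc2ccccc2)c(OCc2ccccc2)c1 | intermediate
15 | lithium [3,4-bis(benzyloxy)-5-methoxyphenyl]tri(propan-2-yloxy)borate | [Li+].COc1cc(cc(OCc2ccccc2)c1OCc1ccccc1)[B-](OC(C)C)(OC(C)C)OC(C)C | intermediate
16 | [3,4-bis(benzyloxy)-5-methoxyphenyl]boronic acid | COc1cc(B(O)O)cc(OCc2ccccc2)c1OCc1ccccc1 | intermediate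
17 | tert-butyl (3S)-3-[5-(benzyloxy)-2-(2-bromoprop-2-en-1-yl)-4-methoxyphenyl]-3-[3,4-bis(benzyloxy)-5-methoxyphenyl]propanoate | COc1cc(CC(Br)=C)c(cc1OCc1ccccc1)[C@H](c1cc(OCc2ccccc2)c(OCc2ccccc2)c(OC)c1)CC(=O)OC(C)(C)C | intermediate
18 | tert-butyl (3S)-3-[5-(benzyloxy)-2-(2-bromoprop-2-en-1-yl)-4-methoxyphenyl]-3-[3,4-bis(benzyloxy)-5-methoxyphenyl]-2-hydroxypropanoate (C2 epimers, C2 left undefined) | COc1cc(CC(Br)=C)c(cc1OCc1ccccc1)[C@H](c1cc(OCc2ccccc2)c(OCc2ccccc2)c(OC)c1)C(O)C(=O)OC(C)(C)C | intermediate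
19 | tert-butyl (3S)-2-(benzyloxy)-3-[5-(benzyloxy)-2-(2-bromoprop-2-en-1-yl)-4-methoxyphenyl]-3-[3,4-bis(benzyloxy)-5-methoxyphenyl]propanoate (C2 epimers, C2 left undefined) | COc1cc(CC(Br)=C)c(cc1OCc1ccccc1)[C@H](c1cc(OCc2ccccc2)c(OCc2ccccc2)c(OC)c1)C(OCc1ccccc1)C(=O)OC(C)(C)C | intermediate
20 | tert-butyl (1S,2S)-2,7-bis(benzyloxy)-1-[3,4-bis(benzyloxy)-5-methoxyphenyl]-6-methoxy-3-methylidene-1,2,3,4-tetrahydronaphthalene-2-carboxylate | COc1cc2c(cc1OCc1ccccc1)[C@H](c1cc(OCc3ccccc3)c(OCc3ccccc3)c(OC)c1)[C@@](OCc1ccccc1)(C(=O)OC(C)(C)C)C(=C)C2 | intermediate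
21 | trimethylsilyl (1S,2S)-2,7-bis(benzyloxy)-1-[3,4-bis(benzyloxy)-5-methoxyphenyl]-6-methoxy-3-methylidene-1,2,3,4-tetrahydronaphthalene-2-carboxylate | COc1cc2c(cc1OCc1ccccc1)[C@H](c1cc(OCc3ccccc3)c(OCc3ccccc3)c(OC)c1)[C@@](OCc1ccccc1)(C(=O)O[Si](C)(C)C)C(=C)C2 | intermediate
22 | (1S,2S)-2,7-bis(benzyloxy)-1-[3,4-bis(benzyloxy)-5-methoxyphenyl]-6-methoxy-3-methylidene-1,2,3,4-tetrahydronaphthalene-2-carboxylic acid | COc1cc2c(cc1OCc1ccccc1)[C@H](c1cc(OCc3ccccc3)c(OCc3ccccc3)c(OC)c1)[C@@](OCc1ccccc1)(C(=O)O)C(=C)C2 | intermediate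
23 | (1S,2S,3S)-2,7-bis(benzyloxy)-1-[3,4-bis(benzyloxy)-5-methoxyphenyl]-3-hydroxy-3-(iodomethyl)-6-methoxy-1,2,3,4-tetrahydronaphthalene-2-carboxylic acid β-lactone (cis-fused at C2–C3) | COc1cc2c(cc1OCc1ccccc1)[C@H](c1cc(OCc3ccccc3)c(OCc3ccccc3)c(OC)c1)[C@@](OCc1ccccc1)(C(=O)O3)[C@]3(CI)C2 | intermediate
24 | (1S,2S,3S)-2,7-bis(benzyloxy)-1-[3,4-bis(benzyloxy)-5-methoxyphenyl]-3-hydroxy-3-(iodomethyl)-6-methoxy-1,2,3,4-tetrahydronaphthalene-2-carboxylic acid | COc1cc2c(cc1OCc1ccccc1)[C@H](c1cc(OCc3ccccc3)c(OCc3ccccc3)c(OC)c1)[C@@](OCc1ccccc1)(C(=O)O)[C@](O)(CI)C2 | intermediate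
25 | (1S,2S,3R)-2,7-bis(benzyloxy)-1-[3,4-bis(benzyloxy)-5-methoxyphenyl]-6-methoxy-1,2,3,4-tetrahydronaphthalene-2-carboxylic acid carrying a spiro-oxirane at C3 (ring atoms C3, C9, O3) | COc1cc2c(cc1OCc1ccccc1)[C@H](c1cc(OCc3ccccc3)c(OCc3ccccc3)c(OC)c1)[C@@](OCc1ccccc1)(C(=O)O)[C@]3(CO3)C2 | intermediate
26 | (1S,2S,3R)-2,7-bis(benzyloxy)-1-[3,4-bis(benzyloxy)-5-methoxyphenyl]-3-hydroxy-3-(hydroxymethyl)-6-methoxy-1,2,3,4-tetrahydronaphthalene-2-carboxylic acid | COc1cc2c(cc1OCc1ccccc1)[C@H](c1cc(OCc3ccccc3)c(OCc3ccccc3)c(OC)c1)[C@@](OCc1ccccc1)(C(=O)O)[C@](O)(CO)C2 | intermediate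
27 | plicatic acid, (1S,2S,3R)-1-(3,4-dihydroxy-5-methoxyphenyl)-2,3,7-trihydroxy-3-(hydroxymethyl)-6-methoxy-1,2,3,4-tetrahydronaphthalene-2-carboxylic acid | COc1cc2c(cc1O)[C@H](c1cc(O)c(O)c(OC)c1)[C@@](O)(C(=O)O)[C@](O)(CO)C2 | target

**Step count and risks**
Total: 15 steps. Longest linear sequence: 12 steps (1–4, then 8–15, from 1); the boronic acid branch (steps 5–7) joins at step 8.

Step 11. Reductive elimination from palladium at the fully substituted enolate carbon, flanked by the diarylmethyl group, may be slow enough for proto-debromination or base-induced loss of HBr from the bromoallyl arm to take over, and the two enolate faces may not be told apart well enough. The fallback sets out from 2 and comes back at 20; it makes the C2–C3 bond by a reversible Dieckmann acylation and adds the methylene carbon afterwards. Aldehyde 2 is olefinated with 8 as in step 4 to tert-butyl (2E)-3-[5-(benzyloxy)-2-bromo-4-methoxyphenyl]prop-2-enoate F1. Rhodium-catalysed arylation with 16 under the conditions of step 8, which tolerate aryl bromides, should give tert-butyl (3S)-3-[5-(benzyloxy)-2-bromo-4-methoxyphenyl]-3-[3,4-bis(benzyloxy)-5-methoxyphenyl]propanoate F2. Enolate hydroxylation and O-benzylation as in steps 9 and 10 lead to the 2-hydroxy ester F3 and the 2-benzyloxy ester F4 (C2 epimers). Palladium-catalysed coupling of the aryl bromide with the Reformatsky reagent BrZnCH2CO2Me (Pd(dba)2, Q-Phos, THF, rt) installs the arylacetate arm in tert-butyl (3S)-2-(benzyloxy)-3-[5-(benzyloxy)-4-methoxy-2-(2-methoxy-2-oxoethyl)phenyl]-3-[3,4-bis(benzyloxy)-5-methoxyphenyl]propanoate F5. KOt-Bu (1.1 equiv, THF, rt) should then close the C2 enolate onto the methyl ester to give tert-butyl (1S,2S)-2,7-bis(benzyloxy)-1-[3,4-bis(benzyloxy)-5-methoxyphenyl]-6-methoxy-3-oxo-1,2,3,4-tetrahydronaphthalene-2-carboxylate F6. This closure is driven by deprotonation at C4 and is reversible, so the more stable C2 epimer (tert-butyl ester trans to the C1 aryl group) should accumulate. Lombardo–Takai methylenation (Zn, CH2Br2, TiCl4, THF/CH2Cl2), which tolerates enolisable ketones and esters, converts F6 into 20.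

Step 13. The 4-exo closure against the congested C2 may be slow, which would give time for iodination of the electron-rich rings or for reversal and isomerisation of the strained lactone. The fallback sets out from 22 and comes back at 26 without a new compound: Upjohn dihydroxylation (OsO4 cat., NMO, acetone/H2O, rt). Osmium tetroxide is expected to approach the exocyclic alkene anti to the pseudoaxial C1 aryl group, which is the C10 face, so O3 should again end cis to C10 and C9 receives its hydroxyl in the same operation. Control is then steric instead of being enforced by ring fusion, and the diastereomer ratio would have to be checked.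

Step 14. Opening of the spiro-epoxide by hydroxide at C9 next to the carboxylate may be sluggish, so the epoxide could persist or the β-lactone could fragment on heating before it is hydrolysed. The fallback sets out from 23 and comes back at 27; it brings in the C9 oxygen as a benzyl ether on a neutral ester. BnONa in benzyl alcohol/THF at 0 °C opens the lactone and closes the epoxide to the benzyl ester of the spiro-epoxy acid F7. Warming to 80 °C with BnONa (0.3 equiv) in benzyl alcohol opens the oxirane at C9 to benzyl (1S,2S,3R)-2,7-bis(benzyloxy)-3-[(benzyloxy)methyl]-1-[3,4-bis(benzyloxy)-5-methoxyphenyl]-3-hydroxy-6-methoxy-1,2,3,4-tetrahydronaphthalene-2-carboxylate F8; in this protic solvent the tertiary C3 alkoxide is not present in an amount that would allow retro-aldol cleavage. Hydrogenolysis under the conditions of step 15 removes all six benzyl groups and gives 27.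

**Further compounds**
F1 | step 11 | tert-butyl (2E)-3-[5-(benzyloxy)-2-bromo-4-methoxyphenyl]prop-2-enoate | COc1cc(Br)c(/C=C/C(=O)OC(C)(C)C)cc1OCc1ccccc1
F2 | step 11 | tert-butyl (3S)-3-[5-(benzyloxy)-2-bromo-4-methoxyphenyl]-3-[3,4-bis(benzyloxy)-5-methoxyphenyl]propanoate | COc1cc(Br)c(cc1OCc1ccccc1)[C@H](c1cc(OCc2ccccc2)c(OCc2ccccc2)c(OC)c1)CC(=O)OC(C)(C)C
F3 | step 11 | tert-butyl (3S)-3-[5-(benzyloxy)-2-bromo-4-methoxyphenyl]-3-[3,4-bis(benzyloxy)-5-methoxyphenyl]-2-hydroxypropanoate (C2 epimers) | COc1cc(Br)c(cc1OCc1ccccc1)[C@H](c1cc(OCc2ccccc2)c(OCc2ccccc2)c(OC)c1)C(O)C(=O)OC(C)(C)C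
F4 | step 11 | tert-butyl (3S)-2-(benzyloxy)-3-[5-(benzyloxy)-2-bromo-4-methoxyphenyl]-3-[3,4-bis(benzyloxy)-5-methoxyphenyl]propanoate (C2 epimers) | COc1cc(Br)c(cc1OCc1ccccc1)[C@H](c1cc(OCc2ccccc2)c(OCc2ccccc2)c(OC)c1)C(OCc1ccccc1)C(=O)OC(C)(C)C
F5 | step 11 | tert-butyl (3S)-2-(benzyloxy)-3-[5-(benzyloxy)-4-methoxy-2-(2-methoxy-2-oxoethyl)phenyl]-3-[3,4-bis(benzyloxy)-5-methoxyphenyl]propanoate (C2 epimers) | COc1cc(CC(=O)OC)c(cc1OCc1ccccc1)[C@H](c1cc(OCc2ccccc2)c(OCc2ccccc2)c(OC)c1)C(OCc1ccccc1)C(=O)OC(C)(C)C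
F6 | step 11 | tert-butyl (1S,2S)-2,7-bis(benzyloxy)-1-[3,4-bis(benzyloxy)-5-methoxyphenyl]-6-methoxy-3-oxo-1,2,3,4-tetrahydronaphthalene-2-carboxylate | COc1cc2c(cc1OCc1ccccc1)[C@H](c1cc(OCc3ccccc3)c(OCc3ccccc3)c(OC)c1)[C@@](OCc1ccccc1)(C(=O)OC(C)(C)C)C(=O)C2
F0 | step 13 | none | none
F7 | step 14 | benzyl (1S,2S,3R)-2,7-bis(benzyloxy)-1-[3,4-bis(benzyloxy)-5-methoxyphenyl]-6-methoxy-1,2,3,4-tetrahydronaphthalene-2-carboxylate carrying a spiro-oxirane at C3 (ring atoms C3, C9, O3) | COc1cc2c(cc1OCc1ccccc1)[C@H](c1cc(OCc3ccccc3)c(OCc3ccccc3)c(OC)c1)[C@@](OCc1ccccc1)(C(=O)OCc1ccccc1)[C@]3(CO3)C2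
F8 | step 14 | benzyl (1S,2S,3R)-2,7-bis(benzyloxy)-3-[(benzyloxy)methyl]-1-[3,4-bis(benzyloxy)-5-methoxyphenyl]-3-hydroxy-6-methoxy-1,2,3,4-tetrahydronaphthalene-2-carboxylate | COc1cc2c(cc1OCc1ccccc1)[C@H](c1cc(OCc3ccccc3)c(OCc3ccccc3)c(OC)c1)[C@@](OCc1ccccc1)(C(=O)OCc1ccccc1)[C@](O)(COCc1ccccc1)C2
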